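## Retrosynthetic overview

1. The two esters are attached last: the C8 ester comes from a C8 alcohol and (S)-2-methyloxirane-2-carboxylic acid, the C13 acetate from a triol, and C8 is set by reagent-controlled reduction of a C8 ketone.
2. The C5=C6 enol-lactone alkene comes from E1cB loss of a C5 silyloxy group after ring closure; the ten-membered ring is closed at C7–C8 by a CrCl2/NiCl2 coupling of a β-iodobutenolide with a C8 aldehyde.
3. Fragment union is an intermolecular vinylogous Mukaiyama aldol that makes C5–C6 from a tetrahydrofuran (THF) aldehyde and a 4-iodobutenolide (as its 2-silyloxyfuran).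
4. The THF aldehyde comes from (R)-linalool (allylic oxidation, Sharpless epoxidation, 5-exo epoxide opening, one-carbon homologation, ozonolysis); the iodobutenolide from but-2-yne-1,4-diol (allenoate, iodolactonisation); the acid from 2-methylprop-2-en-1-ol.
5. Ring order: THF ring (step 3), butenolide (step 11), ten-membered carbocycle (step 17).

Assumption: the target is the compound defined by the SMILES. Locants C1–C15 are germacrane locants (ring C1–C10; lactone C6–O–C12(=O)–C11=C7; C13 = CH2OAc carbon; C14 = methyl on C10; C15 = methyl on C4). Compounds 21–25 are carried as epimer mixtures at C5/C6 (24 also at C8), because these centres are later removed or reset; their SMILES leave those centres open.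

## Route

### THF aldehyde (C1–C5, C8–C10)

Step 1
Reactants: 1 (R)-(−)-linalool
Product: 3 (2E,6R)-2,6-dimethylocta-2,7-diene-1,6-diol, via enal 2 (not isolated)
Conditions: SeO2 (0.1 equiv), t-BuOOH (2 equiv), salicylic acid (0.1 equiv), CH2Cl2, 0 °C to rt; then NaBH4, MeOH, 0 °C
Reagents that add atoms: tert-butyl hydroperoxide, CC(C)(C)OO (terminal oxygen source, delivered through SeO2, O=[Se]=O)
Why: Catalytic SeO2 allylic oxidation (ene reaction, then [2,3]-sigmatropic shift) attacks only the (E)-methyl group of the trisubstituted alkene, the NaBH4 quench returns over-oxidised enal 2 to the same allylic alcohol, and the carbinol stereocentre is untouched.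

Step 2
Reactants: 3 (2E,6R)-2,6-dimethylocta-2,7-diene-1,6-diol
Product: 4 (3R)-5-[(2R,3R)-3-(hydroxymethyl)-3-methyloxiran-2-yl]-3-methylpent-1-en-3-ol
Conditions: Ti(OiPr)4 (10 mol %), D-(−)-diethyl tartrate (12 mol %), t-BuOOH (anhydrous, 2 equiv), 4 Å MS, CH2Cl2, −20 °C
Reagents that add atoms: tert-butyl hydroperoxide, CC(C)(C)OO
Why: Sharpless asymmetric epoxidation: the primary allylic alcohol directs the titanium tartrate catalyst to its own trisubstituted alkene (the tertiary vinyl carbinol is inert), and D-(−)-tartrate gives the (2R,3R)-epoxide, which fixes C10 and, after inversion, C1.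

Step 3
Reactants: 4 (3R)-5-[(2R,3R)-3-(hydroxymethyl)-3-methyloxiran-2-yl]-3-methylpent-1-en-3-ol
Product: 5 (2R)-2-[(2S,5R)-5-ethenyl-5-methyloxolan-2-yl]propane-1,2-diol
Conditions: camphor-10-sulfonic acid (10 mol %), CH2Cl2, 0 °C
Reagents that add atoms: none
Why: Acid-catalysed 5-exo-tet epoxide opening by the tertiary hydroxyl at the epoxide CH carbon (remote from the electron-withdrawing CH2OH) proceeds with inversion, giving C1 (S) with its side chain cis to the vinyl group on the THF ring, while C10 keeps its C–O bond (R).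

Step 4
Reactants: 5 (2R)-2-[(2S,5R)-5-ethenyl-5-methyloxolan-2-yl]propane-1,2-diol
Product: 7 (2S,5R)-5-ethenyl-5-methyl-2-[(2R)-2-methyloxiran-2-yl]oxolane, via monotosylate 6 (not isolated)
Conditions: NaH (2.5 equiv), N-tosylimidazole (1.1 equiv), THF, 0 °C to rt
Reagents that add atoms: N-tosylimidazole, Cc1ccc(cc1)S(=O)(=O)n1ccnc1 (its tosyl group is present in 6 only)
Why: Selective sulfonylation of the primary alkoxide followed by intramolecular Williamson displacement by the tertiary alkoxide closes the terminal epoxide without breaking the C10–O bond, so C10 stays R.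

Step 5
Reactants: 7 (2S,5R)-5-ethenyl-5-methyl-2-[(2R)-2-methyloxiran-2-yl]oxolane
Product: 9 (3R)-3-[(2S,5R)-5-ethenyl-5-methyloxolan-2-yl]butane-1,3-diol, via silane 8 (not isolated)
Conditions: ClCH2SiMe2(OiPr), Mg, THF; then 7, CuI (10 mol %), THF, −30 to 0 °C; then 30% H2O2, KF, KHCO3, THF/MeOH, rt
Reagents that add atoms: {[dimethyl(propan-2-yloxy)silyl]methyl}magnesium chloride, CC(C)O[Si](C)(C)C[Mg]Cl; hydrogen peroxide, OO
Why: Copper-catalysed Grignard opening of the 2,2-disubstituted epoxide at its CH2 terminus installs C8 as a masked hydroxymethyl group, and Tamao oxidation turns the C–Si bond into C–OH without touching any stereocentre (a cyclic siloxane formed from the magnesium alkoxide is oxidised to the same diol).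

Step 6
Reactants: 9 (3R)-3-[(2S,5R)-5-ethenyl-5-methyloxolan-2-yl]butane-1,3-diol
Product: 10 (2S,5R)-2-[(2R)-2,4-bis(triethylsilyloxy)butan-2-yl]-5-ethenyl-5-methyloxolane
Conditions: Et3SiOTf (2.5 equiv), 2,6-lutidine, CH2Cl2, −78 to 0 °C
Reagents that add atoms: triethylsilyl trifluoromethanesulfonate, CC[Si](CC)(CC)OS(=O)(=O)C(F)(F)F
Why: Silyl triflate with 2,6-lutidine silylates both the primary and the hindered tertiary hydroxyl, which prevents hemiacetal formation between the C10 oxygen and the C5 aldehyde made next.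

Step 7
Reactants: 10 (2S,5R)-2-[(2R)-2,4-bis(triethylsilyloxy)butan-2-yl]-5-ethenyl-5-methyloxolane
Product: 11 (2R,5S)-5-[(2R)-2,4-bis(triethylsilyloxy)butan-2-yl]-2-methyloxolane-2-carbaldehyde
Conditions: O3, CH2Cl2, −78 °C; then PPh3, −78 °C to rt
Reagents that add atoms: ozone, [O-][O+]=O
Why: Ozonolysis with reductive work-up cleaves the only alkene to a non-enolisable α-alkoxy aldehyde, so C4 cannot epimerise.

### Iodobutenolide (C6, C7, C11–C13)

Step 8
Reactants: 12 but-2-yne-1,4-diol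
Product: 13 4-{[tert-butyl(diphenyl)silyl]oxy}but-2-yn-1-ol
Conditions: TBDPSCl (1 equiv), imidazole, 12 (3 equiv), DMF, 0 °C to rt
Reagents that add atoms: tert-butyl(chloro)diphenylsilane, CC(C)(C)[Si](Cl)(c1ccccc1)c1ccccc1
Why: Statistical monosilylation of a cheap symmetrical diol used in excess gives the mono-TBDPS ether, a robust group that is a poor leaving group at the future C13.

Step 9
Reactants: 13 4-{[tert-butyl(diphenyl)silyl]oxy}but-2-yn-1-ol
Product: 14 4-{[tert-butyl(diphenyl)silyl]oxy}but-2-yn-1-yl methyl carbonate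
Conditions: ClCO2Me, pyridine, CH2Cl2, 0 °C
Reagents that add atoms: methyl chloroformate, COC(=O)Cl
Why: Acylation of the primary propargylic alcohol gives the carbonate needed for ionisation by palladium.

Step 10
Reactants: 14 4-{[tert-butyl(diphenyl)silyl]oxy}but-2-yn-1-yl methyl carbonate
Product: 15 methyl 2-({[tert-butyl(diphenyl)silyl]oxy}methyl)buta-2,3-dienoate
Conditions: Pd(OAc)2 (3 mol %), PPh3 (12 mol %), CO (10 atm), MeOH, 45 °C
Reagents that add atoms: carbon monoxide, [C-]#[O+]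
Why: Tsuji carbonylation: zerovalent palladium ionises the propargylic carbonate in SN2′ fashion to an allenylpalladium methoxide that inserts CO and is trapped by methoxide, which places the ester carbon (C12) on the carbon that already carries C13.

Step 11
Reactants: 15 methyl 2-({[tert-butyl(diphenyl)silyl]oxy}methyl)buta-2,3-dienoate
Product: 16 3-({[tert-butyl(diphenyl)silyl]oxy}methyl)-4-iodofuran-2(5H)-one
Conditions: I2 (2 equiv), NaHCO3, MeCN/H2O (15:1), rt
Reagents that add atoms: iodine, II; water, O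
Why: Electrophilic iodolactonisation of the 2,3-allenoate: iodine activates the terminal double bond, the ester carbonyl oxygen closes the five-membered ring at the CH2 terminus and the methyl group is lost on hydrolysis, giving the β-iodobutenolide with iodine on C7.

### Acid side chain

Step 12
Reactants: 17 2-methylprop-2-en-1-ol
Product: 18 [(2R)-2-methyloxiran-2-yl]methanol
Conditions: Ti(OiPr)4 (5 mol %), D-(−)-diethyl tartrate (6 mol %), t-BuOOH, 4 Å MS, CH2Cl2, −20 °C
Reagents that add atoms: tert-butyl hydroperoxide, CC(C)(C)OO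
Why: Sharpless asymmetric epoxidation of the 1,1-disubstituted allylic alcohol with D-(−)-tartrate gives the (R)-epoxy alcohol, the same facial sense as in step 2.

Step 13
Reactants: 18 [(2R)-2-methyloxiran-2-yl]methanol
Product: 19 (2S)-2-methyloxirane-2-carboxylic acid
Conditions: RuCl3·xH2O (2 mol %), NaIO4 (3 equiv), MeCN/EtOAc/H2O, 0 °C to rt; used crude
Reagents that add atoms: sodium periodate, [Na+].[O-]I(=O)(=O)=O; water, O
Why: Catalytically generated RuO4 oxidises the primary alcohol to the carboxylic acid without opening the epoxide, and the change in CIP priorities alone turns the descriptor from R to S.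

### Fragment union, ring closure and endgame

Step 14
Reactants: 11 (2R,5S)-5-[(2R)-2,4-bis(triethylsilyloxy)butan-2-yl]-2-methyloxolane-2-carbaldehyde + 16 3-({[tert-butyl(diphenyl)silyl]oxy}methyl)-4-iodofuran-2(5H)-one
Product: 21 5-{[(2R,5S)-5-[(2R)-2,4-bis(triethylsilyloxy)butan-2-yl]-2-methyloxolan-2-yl](tert-butyldimethylsilyloxy)methyl}-3-({[tert-butyl(diphenyl)silyl]oxy}methyl)-4-iodofuran-2(5H)-one (C5/C6 epimer mixture), via silyloxyfuran 20 (not isolated)
Conditions: 16 (1.3 equiv), i-Pr2NEt (3 equiv), TBSOTf (2.4 equiv), CH2Cl2, −78 °C; then 11, −78 to −40 °C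
Reagents that add atoms: tert-butyldimethylsilyl trifluoromethanesulfonate, CC(C)(C)[Si](C)(C)OS(=O)(=O)C(F)(F)F
Why: Vinylogous Mukaiyama aldol addition: soft enolisation gives 2-silyloxyfuran 20, which attacks the silyl-triflate-activated, non-enolisable aldehyde through its γ-carbon (C6), and the aldolate is silylated in situ; the new C5 and C6 centres need no control because both become sp2 in step 19.

Step 15
Reactants: 21 C5-silyloxy aldol adduct (bis-TES)
Product: 22 5-{[(2R,5S)-5-[(2R)-4-hydroxy-2-(triethylsilyloxy)butan-2-yl]-2-methyloxolan-2-yl](tert-butyldimethylsilyloxy)methyl}-3-({[tert-butyl(diphenyl)silyl]oxy}methyl)-4-iodofuran-2(5H)-one (C5/C6 epimer mixture)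
Conditions: pyridinium p-toluenesulfonate (0.2 equiv), MeOH/CH2Cl2 (1:1), 0 °C
Reagents that add atoms: none
Why: Acid-catalysed methanolysis removes the unhindered primary triethylsilyl ether much faster than the tertiary TES, secondary TBS or TBDPS ethers.

Step 16
Reactants: 22 C8 primary alcohol
Product: 23 5-{[(2R,5S)-2-methyl-5-[(2R)-4-oxo-2-(triethylsilyloxy)butan-2-yl]oxolan-2-yl](tert-butyldimethylsilyloxy)methyl}-3-({[tert-butyl(diphenyl)silyl]oxy}methyl)-4-iodofuran-2(5H)-one (C5/C6 epimer mixture)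
Conditions: Dess–Martin periodinane, NaHCO3, CH2Cl2, 0 °C to rt
Reagents that add atoms: none
Why: Dess–Martin oxidation under buffered, non-basic conditions gives the β-silyloxy aldehyde without elimination and without touching the iodobutenolide.

Step 17
Reactants: 23 iodo aldehyde
Product: 24 (1S,4R,10R)-5-(tert-butyldimethylsilyloxy)-13-{[tert-butyl(diphenyl)silyl]oxy}-1,4-epoxy-8-hydroxy-10-(triethylsilyloxy)germacr-7(11)-en-12,6-olide (C5/C6/C8 epimer mixture)
Conditions: CrCl2 (10 equiv), NiCl2 (0.1 equiv), DMSO/THF, rt, 0.003 M, slow addition of 23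
Reagents that add atoms: none
Why: Nozaki–Hiyama–Kishi reaction: zerovalent nickel inserts into the C7–iodine bond, transmetalation gives an alkenylchromium species of trivalent chromium that adds only to the aldehyde, and the cis-2,5-disubstituted THF holds both chains on one face for ten-membered ring closure; the C8 configuration is not relied on because it is reset in steps 18 and 20.

Step 18
Reactants: 24 macrocyclic C8 alcohol
Product: 25 (1S,4R,10R)-5-(tert-butyldimethylsilyloxy)-13-{[tert-butyl(diphenyl)silyl]oxy}-1,4-epoxy-8-oxo-10-(triethylsilyloxy)germacr-7(11)-en-12,6-olide (C5/C6 epimer mixture)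
Conditions: Dess–Martin periodinane, NaHCO3, CH2Cl2, 0 °C
Reagents that add atoms: none
Why: Dess–Martin oxidation of the allylic alcohol converges all C8 epimers on one ketone.

Step 19
Reactants: 25 macrocyclic C8 ketone
Product: 26 (1S,4R,5E,10R)-13-{[tert-butyl(diphenyl)silyl]oxy}-1,4-epoxy-8-oxo-10-(triethylsilyloxy)germacra-5,7(11)-dien-12,6-olide
Conditions: DBU (1,8-diazabicyclo[5.4.0]undec-7-ene, 2 equiv), CH2Cl2, 0 °C to rt
Reagents that add atoms: none
Why: E1cB elimination: DBU removes the doubly activated C6 proton to give a 2-furanolate that expels the C5 silyloxide, and the bridged bicyclic framework allows only the ring-cis (5E) exocyclic alkene of the target.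

Step 20
Reactants: 26 dienone lactone
Product: 27 (1S,4R,5E,8S,10R)-13-{[tert-butyl(diphenyl)silyl]oxy}-1,4-epoxy-8-hydroxy-10-(triethylsilyloxy)germacra-5,7(11)-dien-12,6-olide
Conditions: (R)-2-methyl-CBS-oxazaborolidine [(R)-1-methyl-3,3-diphenyltetrahydro-1H,3H-pyrrolo[1,2-c][1,3,2]oxazaborole] (0.3 equiv), catecholborane (2 equiv), toluene/CH2Cl2, −78 °C
Reagents that add atoms: none
Why: Corey–Bakshi–Shibata reduction: the (R)-oxazaborolidine activates catecholborane and delivers hydride to the ketone face defined by the large alkenyl (C7) and small CH2 (C9) groups, giving the 8S alcohol by 1,2-reduction.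

Step 21
Reactants: 27 8S alcohol (bis-silyl ether)
Product: 28 (1S,4R,5E,8S,10R)-1,4-epoxy-8,10,13-trihydroxygermacra-5,7(11)-dien-12,6-olide
Conditions: HF·pyridine, pyridine, THF, 0 °C to rt
Reagents that add atoms: none
Why: Fluoride-mediated desilylation removes the primary TBDPS and tertiary TES ethers under mildly acidic conditions that leave the enol lactone and the allylic alcohols untouched.

Step 22
Reactants: 28 triol
Product: 29 (1S,4R,5E,8S,10R)-13-acetoxy-1,4-epoxy-8,10-dihydroxygermacra-5,7(11)-dien-12,6-olide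
Conditions: AcCl (1.05 equiv), 2,4,6-collidine, CH2Cl2, −78 °C
Reagents that add atoms: acetyl chloride, CC(=O)Cl
Why: Kinetically controlled acetylation at low temperature with a hindered pyridine base acylates the primary C13 hydroxyl in preference to the hindered secondary C8 hydroxyl, and the tertiary C10 hydroxyl is inert.

Step 23
Reactants: 29 13-acetate diol + 19 (2S)-2-methyloxirane-2-carboxylic acid
Product: 30 (1S,4R,5E,8S,10R)-13-acetoxy-1,4-epoxy-10-hydroxy-8-{[(2S)-2-methyloxirane-2-carbonyl]oxy}germacra-5,7(11)-dien-12,6-olide (CNP0142137.1)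
Conditions: 19 (2 equiv), DCC, 4-(dimethylamino)pyridine (0.2 equiv), CH2Cl2, 0 °C to rt
Reagents that add atoms: none
Why: Steglich esterification acylates the only reactive (secondary) hydroxyl with retention at C8 and leaves the tertiary C10 alcohol free; the epoxide stereocentre comes unchanged from 19.

## Compound list

1 | (3R)-3,7-dimethylocta-1,6-dien-3-ol, (R)-(−)-linalool | C=C[C@](C)(O)CCC=C(C)C | starting material
2 | (2E,6R)-6-hydroxy-2,6-dimethylocta-2,7-dienal | C=C[C@](C)(O)CC/C=C(\C)C=O | intermediate (not isolated)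
3 | (2E,6R)-2,6-dimethylocta-2,7-diene-1,6-diol | C=C[C@](C)(O)CC/C=C(\C)CO | intermediate
4 | (3R)-5-[(2R,3R)-3-(hydroxymethyl)-3-methyloxiran-2-yl]-3-methylpent-1-en-3-ol | C=C[C@](C)(O)CC[C@H]1O[C@]1(C)CO | intermediate
5 | (2R)-2-[(2S,5R)-5-ethenyl-5-methyloxolan-2-yl]propane-1,2-diol | C=C[C@@]1(C)CC[C@H](O1)[C@](C)(O)CO | intermediate
6 | (2R)-2-[(2S,5R)-5-ethenyl-5-methyloxolan-2-yl]-2-hydroxypropyl 4-methylbenzenesulfonate | C=C[C@@]1(C)CC[C@H](O1)[C@](C)(O)COS(=O)(=O)c1ccc(C)cc1 | intermediate (not isolated)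
7 | (2S,5R)-5-ethenyl-5-methyl-2-[(2R)-2-methyloxiran-2-yl]oxolane | C=C[C@@]1(C)CC[C@H](O1)[C@@]2(C)CO2 | intermediate
8 | (2R)-4-[dimethyl(propan-2-yloxy)silyl]-2-[(2S,5R)-5-ethenyl-5-methyloxolan-2-yl]butan-2-ol | C=C[C@@]1(C)CC[C@H](O1)[C@](C)(O)CC[Si](C)(C)OC(C)C | intermediate (not isolated)
9 | (3R)-3-[(2S,5R)-5-ethenyl-5-methyloxolan-2-yl]butane-1,3-diol | C=C[C@@]1(C)CC[C@H](O1)[C@](C)(O)CCO | intermediate
10 | (2S,5R)-2-[(2R)-2,4-bis(triethylsilyloxy)butan-2-yl]-5-ethenyl-5-methyloxolane | C=C[C@@]1(C)CC[C@H](O1)[C@](C)(O[Si](CC)(CC)CC)CCO[Si](CC)(CC)CC | intermediate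
11 | (2R,5S)-5-[(2R)-2,4-bis(triethylsilyloxy)butan-2-yl]-2-methyloxolane-2-carbaldehyde | O=C[C@@]1(C)CC[C@H](O1)[C@](C)(O[Si](CC)(CC)CC)CCO[Si](CC)(CC)CC | intermediate
12 | but-2-yne-1,4-diol | OCC#CCO | starting material
13 | 4-{[tert-butyl(diphenyl)silyl]oxy}but-2-yn-1-ol | OCC#CCO[Si](c1ccccc1)(c1ccccc1)C(C)(C)C | intermediate
14 | 4-{[tert-butyl(diphenyl)silyl]oxy}but-2-yn-1-yl methyl carbonate | COC(=O)OCC#CCO[Si](c1ccccc1)(c1ccccc1)C(C)(C)C | intermediate
15 | methyl 2-({[tert-butyl(diphenyl)silyl]oxy}methyl)buta-2,3-dienoate | C=C=C(CO[Si](c1ccccc1)(c1ccccc1)C(C)(C)C)C(=O)OC | intermediate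
16 | 3-({[tert-butyl(diphenyl)silyl]oxy}methyl)-4-iodofuran-2(5H)-one | O=C1OCC(I)=C1CO[Si](c1ccccc1)(c1ccccc1)C(C)(C)C | intermediate
17 | 2-methylprop-2-en-1-ol | C=C(C)CO | starting material
18 | [(2R)-2-methyloxiran-2-yl]methanol | OC[C@]1(C)CO1 | intermediate
19 | (2S)-2-methyloxirane-2-carboxylic acid | OC(=O)[C@]1(C)CO1 | intermediate
20 | 2-(tert-butyldimethylsilyloxy)-3-({[tert-butyl(diphenyl)silyl]oxy}methyl)-4-iodofuran | CC(C)(C)[Si](C)(C)Oc1occ(I)c1CO[Si](c1ccccc1)(c1ccccc1)C(C)(C)C | intermediate (not isolated)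
21 | 5-{[(2R,5S)-5-[(2R)-2,4-bis(triethylsilyloxy)butan-2-yl]-2-methyloxolan-2-yl](tert-butyldimethylsilyloxy)methyl}-3-({[tert-butyl(diphenyl)silyl]oxy}methyl)-4-iodofuran-2(5H)-one, C5/C6 epimer mixture | O=C1OC(C(O[Si](C)(C)C(C)(C)C)[C@@]2(C)CC[C@H](O2)[C@](C)(O[Si](CC)(CC)CC)CCO[Si](CC)(CC)CC)C(I)=C1CO[Si](c1ccccc1)(c1ccccc1)C(C)(C)C | intermediate
22 | 5-{[(2R,5S)-5-[(2R)-4-hydroxy-2-(triethylsilyloxy)butan-2-yl]-2-methyloxolan-2-yl](tert-butyldimethylsilyloxy)methyl}-3-({[tert-butyl(diphenyl)silyl]oxy}methyl)-4-iodofuran-2(5H)-one, C5/C6 epimer mixture | O=C1OC(C(O[Si](C)(C)C(C)(C)C)[C@@]2(C)CC[C@H](O2)[C@](C)(O[Si](CC)(CC)CC)CCO)C(I)=C1CO[Si](c1ccccc1)(c1ccccc1)C(C)(C)C | intermediate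
23 | 5-{[(2R,5S)-2-methyl-5-[(2R)-4-oxo-2-(triethylsilyloxy)butan-2-yl]oxolan-2-yl](tert-butyldimethylsilyloxy)methyl}-3-({[tert-butyl(diphenyl)silyl]oxy}methyl)-4-iodofuran-2(5H)-one, C5/C6 epimer mixture | O=C1OC(C(O[Si](C)(C)C(C)(C)C)[C@@]2(C)CC[C@H](O2)[C@](C)(O[Si](CC)(CC)CC)CC=O)C(I)=C1CO[Si](c1ccccc1)(c1ccccc1)C(C)(C)C | intermediate
24 | (1S,4R,10R)-5-(tert-butyldimethylsilyloxy)-13-{[tert-butyl(diphenyl)silyl]oxy}-1,4-epoxy-8-hydroxy-10-(triethylsilyloxy)germacr-7(11)-en-12,6-olide, C5/C6/C8 epimer mixture | O=C1OC2C(O[Si](C)(C)C(C)(C)C)[C@@]3(C)CC[C@H](O3)[C@](C)(O[Si](CC)(CC)CC)CC(O)C2=C1CO[Si](c1ccccc1)(c1ccccc1)C(C)(C)C | intermediate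
25 | (1S,4R,10R)-5-(tert-butyldimethylsilyloxy)-13-{[tert-butyl(diphenyl)silyl]oxy}-1,4-epoxy-8-oxo-10-(triethylsilyloxy)germacr-7(11)-en-12,6-olide, C5/C6 epimer mixture | O=C1OC2C(O[Si](C)(C)C(C)(C)C)[C@@]3(C)CC[C@H](O3)[C@](C)(O[Si](CC)(CC)CC)CC(=O)C2=C1CO[Si](c1ccccc1)(c1ccccc1)C(C)(C)C | intermediate
26 | (1S,4R,5E,10R)-13-{[tert-butyl(diphenyl)silyl]oxy}-1,4-epoxy-8-oxo-10-(triethylsilyloxy)germacra-5,7(11)-dien-12,6-olide | CC(C)(C)[Si](c1ccccc1)(c1ccccc1)OCC1=C2/C(=C\[C@@]3(C)CC[C@H](O3)[C@](C)(O[Si](CC)(CC)CC)CC2=O)OC1=O | intermediate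
27 | (1S,4R,5E,8S,10R)-13-{[tert-butyl(diphenyl)silyl]oxy}-1,4-epoxy-8-hydroxy-10-(triethylsilyloxy)germacra-5,7(11)-dien-12,6-olide | CC(C)(C)[Si](c1ccccc1)(c1ccccc1)OCC1=C2/C(=C\[C@@]3(C)CC[C@H](O3)[C@](C)(O[Si](CC)(CC)CC)C[C@@H]2O)OC1=O | intermediate
28 | (1S,4R,5E,8S,10R)-1,4-epoxy-8,10,13-trihydroxygermacra-5,7(11)-dien-12,6-olide | OCC1=C2/C(=C\[C@@]3(C)CC[C@H](O3)[C@](C)(O)C[C@@H]2O)OC1=O | intermediate
29 | (1S,4R,5E,8S,10R)-13-acetoxy-1,4-epoxy-8,10-dihydroxygermacra-5,7(11)-dien-12,6-olide | CC(=O)OCC1=C2/C(=C\[C@@]3(C)CC[C@H](O3)[C@](C)(O)C[C@@H]2O)OC1=O | intermediate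
30 | (1S,4R,5E,8S,10R)-13-acetoxy-1,4-epoxy-10-hydroxy-8-{[(2S)-2-methyloxirane-2-carbonyl]oxy}germacra-5,7(11)-dien-12,6-olide (CNP0142137.1) | CC(=O)OCC1=C2/C(=C\[C@@]3(C)CC[C@H](O3)[C@](C)(O)C[C@@H]2OC(=O)[C@]2(C)CO2)OC1=O | target

## Step count and risk

Total: 23 steps. Longest linear sequence: 17 steps (steps 1–7, then 14–23).

**Step 17 (CrCl2/NiCl2 ring closure).** This is a ten-membered ring formed from a fully substituted, electron-poor alkenyl iodide. Fallback: close the same C7–C8 bond as a ketone by an intramolecular acyl Stille coupling. Setting out from 22, Pd(PPh3)4 and Me3SnSnMe3 (toluene, 80 °C) exchange iodine for tin to give the stannyl alcohol 5-{[(2R,5S)-5-[(2R)-4-hydroxy-2-(triethylsilyloxy)butan-2-yl]-2-methyloxolan-2-yl](tert-butyldimethylsilyloxy)methyl}-3-({[tert-butyl(diphenyl)silyl]oxy}methyl)-4-(trimethylstannyl)furan-2(5H)-one F3. Dess–Martin periodinane followed by NaClO2/NaH2PO4/2-methyl-2-butene gives the corresponding C8 carboxylic acid F4, and 1-chloro-N,N,2-trimethylprop-1-en-1-amine converts it into the C8 acid chloride F5. Pd2(dba)3 (dba = dibenzylideneacetone) with tri(2-furyl)phosphine in toluene at 0.002 M and 70 °C then closes the ring. This comes back to the route at ketone 25, so step 18 is no longer needed.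

**Step 20 (CBS reduction).** Facial control on a strained macrocyclic ketone with a neopentyl-type CH2 on one side is not guaranteed. Fallback: set C8 by SN2 inversion at the esterification instead of by the reduction. Setting out from 26, NaBH4/CeCl3·7H2O (MeOH, −78 °C) or the enantiomeric oxazaborolidine gives the 8R alcohol (1S,4R,5E,8R,10R)-13-{[tert-butyl(diphenyl)silyl]oxy}-1,4-epoxy-8-hydroxy-10-(triethylsilyloxy)germacra-5,7(11)-dien-12,6-olide F6. HF·pyridine gives the 8-epi-triol (1S,4R,5E,8R,10R)-1,4-epoxy-8,10,13-trihydroxygermacra-5,7(11)-dien-12,6-olide F7, and AcCl/2,4,6-collidine gives the 8-epi-13-acetate (1S,4R,5E,8R,10R)-13-acetoxy-1,4-epoxy-8,10-dihydroxygermacra-5,7(11)-dien-12,6-olide F8. Mitsunobu esterification of F8 with acid 19 (PPh3, diisopropyl azodicarboxylate, toluene, 0 °C) inverts C8 and comes back to the route directly at 30.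

**Step 14 (vinylogous aldol).** The iodinated silyloxyfuran is a weakened nucleophile that meets a hindered α-quaternary aldehyde, and the C–iodine bond may not survive. Fallback: mask the halogen as a stannane during the aldol. Setting out from 16, Bu3SnSnBu3 and Pd(PPh3)4 (toluene, 80 °C) give 3-({[tert-butyl(diphenyl)silyl]oxy}methyl)-4-(tributylstannyl)furan-2(5H)-one F1. The same TBSOTf/i-Pr2NEt aldol with 11 gives the stannylated adduct 5-{[(2R,5S)-5-[(2R)-2,4-bis(triethylsilyloxy)butan-2-yl]-2-methyloxolan-2-yl](tert-butyldimethylsilyloxy)methyl}-3-({[tert-butyl(diphenyl)silyl]oxy}methyl)-4-(tributylstannyl)furan-2(5H)-one F2. Iododestannylation (I2, CH2Cl2, 0 °C) comes back to the route at 21.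

## Further compounds

F1 | step 14 | 3-({[tert-butyl(diphenyl)silyl]oxy}methyl)-4-(tributylstannyl)furan-2(5H)-one | O=C1OCC([Sn](CCCC)(CCCC)CCCC)=C1CO[Si](c1ccccc1)(c1ccccc1)C(C)(C)C
F2 | step 14 | 5-{[(2R,5S)-5-[(2R)-2,4-bis(triethylsilyloxy)butan-2-yl]-2-methyloxolan-2-yl](tert-butyldimethylsilyloxy)methyl}-3-({[tert-butyl(diphenyl)silyl]oxy}methyl)-4-(tributylstannyl)furan-2(5H)-one, C5/C6 epimer mixture | O=C1OC(C(O[Si](C)(C)C(C)(C)C)[C@@]2(C)CC[C@H](O2)[C@](C)(O[Si](CC)(CC)CC)CCO[Si](CC)(CC)CC)C([Sn](CCCC)(CCCC)CCCC)=C1CO[Si](c1ccccc1)(c1ccccc1)C(C)(C)C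
F3 | step 17 | 5-{[(2R,5S)-5-[(2R)-4-hydroxy-2-(triethylsilyloxy)butan-2-yl]-2-methyloxolan-2-yl](tert-butyldimethylsilyloxy)methyl}-3-({[tert-butyl(diphenyl)silyl]oxy}methyl)-4-(trimethylstannyl)furan-2(5H)-one, C5/C6 epimer mixture | O=C1OC(C(O[Si](C)(C)C(C)(C)C)[C@@]2(C)CC[C@H](O2)[C@](C)(O[Si](CC)(CC)CC)CCO)C([Sn](C)(C)C)=C1CO[Si](c1ccccc1)(c1ccccc1)C(C)(C)C
F4 | step 17 | (3R)-3-[(2S,5R)-5-{(tert-butyldimethylsilyloxy)[4-({[tert-butyl(diphenyl)silyl]oxy}methyl)-5-oxo-3-(trimethylstannyl)-2,5-dihydrofuran-2-yl]methyl}-5-methyloxolan-2-yl]-3-(triethylsilyloxy)butanoic acid, C5/C6 epimer mixture | O=C1OC(C(O[Si](C)(C)C(C)(C)C)[C@@]2(C)CC[C@H](O2)[C@](C)(O[Si](CC)(CC)CC)CC(=O)O)C([Sn](C)(C)C)=C1CO[Si](c1ccccc1)(c1ccccc1)C(C)(C)C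
F5 | step 17 | acid chloride of F4, (3R)-3-[(2S,5R)-5-{(tert-butyldimethylsilyloxy)[4-({[tert-butyl(diphenyl)silyl]oxy}methyl)-5-oxo-3-(trimethylstannyl)-2,5-dihydrofuran-2-yl]methyl}-5-methyloxolan-2-yl]-3-(triethylsilyloxy)butanoyl chloride, C5/C6 epimer mixture | O=C1OC(C(O[Si](C)(C)C(C)(C)C)[C@@]2(C)CC[C@H](O2)[C@](C)(O[Si](CC)(CC)CC)CC(=O)Cl)C([Sn](C)(C)C)=C1CO[Si](c1ccccc1)(c1ccccc1)C(C)(C)C
F6 | step 20 | (1S,4R,5E,8R,10R)-13-{[tert-butyl(diphenyl)silyl]oxy}-1,4-epoxy-8-hydroxy-10-(triethylsilyloxy)germacra-5,7(11)-dien-12,6-olide | CC(C)(C)[Si](c1ccccc1)(c1ccccc1)OCC1=C2/C(=C\[C@@]3(C)CC[C@H](O3)[C@](C)(O[Si](CC)(CC)CC)C[C@H]2O)OC1=O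
F7 | step 20 | (1S,4R,5E,8R,10R)-1,4-epoxy-8,10,13-trihydroxygermacra-5,7(11)-dien-12,6-olide | OCC1=C2/C(=C\[C@@]3(C)CC[C@H](O3)[C@](C)(O)C[C@H]2O)OC1=O
F8 | step 20 | (1S,4R,5E,8R,10R)-13-acetoxy-1,4-epoxy-8,10-dihydroxygermacra-5,7(11)-dien-12,6-olide | CC(=O)OCC1=C2/C(=C\[C@@]3(C)CC[C@H](O3)[C@](C)(O)C[C@H]2O)OC1=O
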